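## Retrosynthetic overview

- **Key disconnection:** the C1'–C2' bond of the octyl chain. A heptyl radical adds to a 5-methylidene tetrahydroquinolone, and the resulting planar C5 radical takes H on the face opposite the C8–OMe, which sets C5 cis to C8.
- **Carbocycle (formed second):** the C4a–C5 bond is made by a 6-exo Heck closure of a 5-iodo-4-pyridone carrying an (R)-1-methoxypent-4-enyl chain at C6.
- **Pyridone ring (formed first):** a 1,3,5-triketone condenses with O-methylhydroxylamine. The triketone comes from the dianion of 3-methoxypentane-2,4-dione and an (R)-α-methoxy ester.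
- **C8 stereocentre:** chiral pool, from methyl (R)-glycidate by allyl–copper opening and O-methylation.
- **Order of events:** C8 is fixed first, then the pyridone, then the carbocycle, and C5 last.

Assumption: the target SMILES is read as the cis-(5S,8R) isomer, and commercial allylmagnesium bromide solution and methyl (R)-glycidate are taken as purchasable.

## Route

**Step 1**
Reactants: 1 methoxyacetone; 2 acetic anhydride
Product: 3, 3-methoxypentane-2,4-dione
Conditions: Ac2O, BF3·OEt2, 0 °C → rt; then aq NaOAc, 60 °C
Reagents that add atoms: acetic anhydride (2), CC(=O)OC(C)=O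
Why: Hauser BF3-mediated C-acylation of a ketone goes through the more substituted (methoxy-bearing) enol to give the 3-substituted 2,4-dione, which is freed from its BF2 chelate by acetate hydrolysis; no stereocentre is formed.

**Step 2**
Reactants: 4 methyl (R)-glycidate [methyl (2R)-oxirane-2-carboxylate]; 5 allylmagnesium bromide
Product: 6, methyl (2R)-2-hydroxyhex-5-enoate
Conditions: allylMgBr, CuI (10 mol%), THF, −78 → −40 °C
Reagents that add atoms: allylmagnesium bromide (5), C=CC[Mg]Br
Why: Copper-catalysed Grignard epoxide opening attacks the unsubstituted C3 by SN2 faster than the ester at −78 °C, so the C2–O bond is untouched and the (R) centre (future C8) comes straight from the chiral pool.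

**Step 3**
Reactants: 6 methyl (2R)-2-hydroxyhex-5-enoate; 7 iodomethane
Product: 8, methyl (2R)-2-methoxyhex-5-enoate
Conditions: MeI, Ag2O, MeCN, rt, dark
Reagents that add atoms: iodomethane (7), CI
Why: Purdie methylation etherifies the α-hydroxy ester without a strong base, so the α-centre does not enolise and stays (R).

**Step 4**
Reactants: 3 3-methoxypentane-2,4-dione (2.2 equiv); 8 methyl (2R)-2-methoxyhex-5-enoate
Product: 9, (7R)-3,7-dimethoxyundec-10-ene-2,4,6-trione (C3 is enolisable and unassigned)
Conditions: 3, LDA (2.0 equiv per 3), THF, −78 → 0 °C; then 8, −78 → −20 °C; AcOH quench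
Reagents that add atoms: none
Why: Harris-type Claisen acylation, in which the 1,3-dianion of 3 reacts at its terminal carbanion with the ester and the triketone formed is at once deprotonated at its internal positions by excess dianion (no free amide base), which shields the α-methoxy centre from enolisation so (R) is retained.

**Step 5**
Reactants: 9 triketone; 10 O-methylhydroxylamine hydrochloride
Product: 11, 1,3-dimethoxy-6-[(1R)-1-methoxypent-4-en-1-yl]-2-methylpyridin-4(1H)-one
Conditions: MeONH2·HCl, NaOAc, EtOH, rt → 75 °C; then cat. AcOH, 75 °C
Reagents that add atoms: O-methylhydroxylamine hydrochloride (10), CON.Cl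
Why: Triketone-to-4-pyridone condensation (oxime ether, then N-methoxy enamine, then six-ring cyclodehydration onto the other terminal carbonyl), as in the hydroxylamine route to 1-hydroxy-4-pyridones; it cannot divert to an isoxazole because the oxygen is methylated, and enolisation runs toward the doubly activated C5 methylene, not the C7 stereocentre.

**Step 6**
Reactants: 11 pyridone; 12 N-iodosuccinimide
Product: 13, 5-iodo-1,3-dimethoxy-6-[(1R)-1-methoxypent-4-en-1-yl]-2-methylpyridin-4(1H)-one
Conditions: NIS, MeCN, 0 °C → rt, dark
Reagents that add atoms: N-iodosuccinimide (12), O=C1CCC(=O)N1I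
Why: Electrophilic aromatic iodination takes the only free ring position, the electron-rich C5 (α-carbon of the vinylogous amide), much faster than the isolated alkene reacts.

**Step 7**
Reactants: 13 iodopyridone
Product: 14, (8R)-1,3,8-trimethoxy-2-methyl-5-methylidene-5,6,7,8-tetrahydroquinolin-4(1H)-one
Conditions: Pd(OAc)2 (10 mol%), PPh3 (20 mol%), Ag2CO3, MeCN, 70 °C
Reagents that add atoms: none
Why: Intramolecular Mizoroki–Heck reaction, where 6-exo-trig carbopalladation of the terminal alkene is followed by β-hydride elimination of the only β-H (on C5) to give the exocyclic methylene, with Ag2CO3 scavenging HPdI to suppress exo-to-endo isomerisation; C8 is not touched.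

**Step 8 (key step)**
Reactants: 14 exo-methylene pyridone; 15 1-iodoheptane (5 equiv)
Product: 16, Waltherione K, (5S,8R)-1,3,8-trimethoxy-2-methyl-5-octyl-5,6,7,8-tetrahydroquinolin-4(1H)-one
Conditions: n-C7H15I, Bu3SnH (3 equiv, syringe pump), AIBN (cat.), PhH, 80 °C
Reagents that add atoms: 1-iodoheptane (15), CCCCCCCI (Bu3SnH supplies only H)
Why: Proposed new method: a tin-mediated reductive Giese-type hydroalkylation in which Bu3Sn• abstracts iodine from 15, the heptyl radical adds to the terminal CH2 of the 5-methylidene group (forming C1'–C2') to give a planar, pyridone-conjugated tertiary C5 radical, and Bu3SnH then delivers H axially to C5 on the face opposite the C8–OMe (held pseudoaxial by A1,3 strain with N–OMe), which places octyl cis to OMe and sets 5S; the closest known reaction types are the Giese reductive addition of alkyl iodides to styrenes and the cis-1,4-selective hydrogen delivery to 4-substituted 1-tetralyl sp2 centres (sertraline-type reductions).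

## Compound list

1 | methoxyacetone | COCC(C)=O | starting material
2 | acetic anhydride | CC(=O)OC(C)=O | starting material
3 | 3-methoxypentane-2,4-dione | CC(=O)C(OC)C(C)=O | intermediate
4 | methyl (R)-glycidate | COC(=O)[C@H]1CO1 | starting material
5 | allylmagnesium bromide | C=CC[Mg]Br | starting material
6 | methyl (2R)-2-hydroxyhex-5-enoate | COC(=O)[C@H](O)CCC=C | intermediate
7 | iodomethane | CI | starting material (reagent)
8 | methyl (2R)-2-methoxyhex-5-enoate | COC(=O)[C@H](OC)CCC=C | intermediate
9 | (7R)-3,7-dimethoxyundec-10-ene-2,4,6-trione | CC(=O)C(OC)C(=O)CC(=O)[C@H](OC)CCC=C | intermediate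
10 | O-methylhydroxylamine hydrochloride | CON.Cl | starting material (reagent)
11 | 1,3-dimethoxy-6-[(1R)-1-methoxypent-4-en-1-yl]-2-methylpyridin-4(1H)-one | C=CCC[C@@H](OC)c1cc(=O)c(OC)c(C)n1OC | intermediate
12 | N-iodosuccinimide | O=C1CCC(=O)N1I | starting material (reagent)
13 | 5-iodo-1,3-dimethoxy-6-[(1R)-1-methoxypent-4-en-1-yl]-2-methylpyridin-4(1H)-one | C=CCC[C@@H](OC)c1c(I)c(=O)c(OC)c(C)n1OC | intermediate
14 | (8R)-1,3,8-trimethoxy-2-methyl-5-methylidene-5,6,7,8-tetrahydroquinolin-4(1H)-one | C=C1CC[C@@H](OC)c2c1c(=O)c(OC)c(C)n2OC | intermediate
15 | 1-iodoheptane | CCCCCCCI | starting material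
16 | Waltherione K, (5S,8R)-1,3,8-trimethoxy-2-methyl-5-octyl-5,6,7,8-tetrahydroquinolin-4(1H)-one | CCCCCCCC[C@H]1CC[C@@H](OC)c2c1c(=O)c(OC)c(C)n2OC | target

## Summary

Total steps: 8. Longest linear sequence: 7 (steps 2–8, from methyl (R)-glycidate); step 1 is a one-step side branch.

Steps most likely to fail:

1. **Step 8.** The nucleophilic heptyl radical adds slowly to a fairly electron-rich alkene, and the cis:trans ratio from hydrogen transfer is a prediction, not a precedent on this ring system. Fallback: switch to a two-electron sequence from 14, with 9-BBN hydroboration (H delivered to C5 anti to the OMe, boron on the exocyclic CH2) followed by an sp3–sp3 Suzuki coupling (Pd/PCy3) with 1-bromoheptane.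

2. **Step 7.** The exocyclic alkene may isomerise to the endocyclic one, and Pd(0) may attack the N–OMe bond. Fallback: make the alkyne analogue of 13 (propargyl Grignard in step 2) and close the ring by tin-hydride aryl-radical 6-exo-dig cyclisation, which gives 14 without palladium.

3. **Steps 4–5.** The α-methoxy ketone may partly epimerise, and the N-methoxy pyridone condensation may be low-yielding. Fallback: set C8 after the heterocycle is built. Acylate the dianion of 3 with dimethyl oxalate and cyclise to the 4-pyranone-2-carboxylate, convert to the N-methoxy pyridone, then to the 6-(pent-4-enoyl) ketone via the Weinreb amide and butenyl Grignard. CBS reduction and O-methylation then give 11.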